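The data stem from a simulated flask on assumed constants, noise included.

A small charge of J, 12 mM against 2.5 M of Z, stands in Sunday's flask, where Z goes to D, D to G and G to Q, each step running both ways.

common to all: J 12 mM
- Sunday's: Z 2.5 M; temperature −20 °C; the very flask that is asked about, followed so far
- Wednesday's: Z 1.7 M; temperature −25 °C; run made earlier
- flask: Z 2.5 M; temperature −20 °C; time 5.0 h

| run | time / min | D / % | Z / % |
|---|---|---|---|
| Sunday's | 40.0 | 35 | 57 |
| Sunday's | 80.0 | 40 | 39 |
| Sunday's | 120 | 38 | 29 |
| Sunday's | 180 | 38 | 28 |
| Sunday's | 240 | 37 | 26 |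
| Sunday's | 300 | 34 | 24 |
| Wednesday's | 0.333 | 0 | 99 |
| Wednesday's | 1.00 | 0 | 100 |
| Wednesday's | 1.50 | 0 | 100 |
| Wednesday's | 2.50 | 3 | 98 |
| Wednesday's | 4.00 | 3 | 99 |
| Wednesday's | 5.00 | 4 | 96 |
| Wednesday's | 6.00 | 4 | 96 |

(scatter of a reading: 2 percentage points)

- D that was removed still counts
- the analysis behind the earlier runs scatters by 2 percentage points, standard deviation
- reactions considered so far: Z <-> D; D <-> G; G <-> Q
- additions bring no volume worth counting

- north: at 5.0 h add J, 100% of the amount charged, then wait 10 h
- south-east: at 5.0 h take out 90% of the D then present, then wait 10 h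
- south-west: change nothing and wait 10 h more
- north-east: at 5.0 h raise the temperature by 10 K, then wait 10 h

- D, in percent of the Z first charged, at 5.0 h
- which option adds most D ("none" when 2 percentage points or less is all one gets) (north / south-east / south-west / north-east / none)
- D present, with what was taken out counted in, in percent of the Z first charged, after south-east
- D present, with what was taken out counted in, in percent of the Z first charged, after north-east

From 120 min on, Sunday's readings of D and Z sink together. Sum both over the last four readings and you get 1.37, the balance ratio, D over Z, a reading with its scatter. Multiply the last Z reading, 24%, by it and your D at 5.0 h is 33.0%, beside a D reading of 34%.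

South-east leaves 3.40% of D beside 24% of Z, far from that ratio. If those two share out again by the ratio, D present plus D taken out comes to 46.5%, so you choose south-east.

The forecast says 35%, a little above your figure, and picks south-east with 46%. For north-east it gives 10%: “The leak is then much faster”.

The flask gives 34.5% at 5.0 h, and south-east is best, adding 15 percentage points and reaching 49.2%. North-east reaches 24.7%, which is 15 points above the forecast.

    Z ⇌ D (K = 1.40, k = 0.0180 min⁻¹, Ea = 87.0 kJ mol⁻¹, ΔH = −11.0 kJ mol⁻¹)
    D ⇌ G (K = 0.910, k = 0.0120 min⁻¹, Ea = 80.0 kJ mol⁻¹, ΔH = −26.0 kJ mol⁻¹)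
    G ⇌ Q (K = 2.10, k = 0.00190 min⁻¹, Ea = 89.0 kJ mol⁻¹, ΔH = 20.0 kJ mol⁻¹)
    (constants at −20 °C)

In Sunday's flask Z to D ran early, with 70% of its turnover up to 5.0 h behind it by 60.0 min, and D to G had lifted G to 26.4% by 150 min, while Z still stood at 31.5%. G to Q ran on behind them, its relaxation half-life of 4.12 h longer than the 27.5 min of D and G, and Q stood at 11.2% at 300 min. The balance ratio times that moment's Z of 25.7% is 35.4%, with D at 34.5%. Read at 12 h, the same flask holds Z 21.0%, the ratio times that is 28.9%, and D stands at 28.8%.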